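**Plan**
Atom labels (kept for all intermediates): nine-membered ring C1 (=CH2), C2, C3, C4=C5 (Me), C6, C7, C8 (side chain), C9 (CO2Me); C10 is the ester carbon; side chain C11 (bearing CH2OAc)=C12–C13=C14–C15(Me)2OH.
Retrosynthesis: remove acetate and silyl groups, undo a 1,3-hydroxyl shift, cut C12–C13 (alkenylzinc + 2-substituted acrolein); re-join C10 to C5 with a mesylate on C4; cut C9–C1 (ketone α-alkenylation) and C4–C5 (aldol) back to (S)-carvone and 4-bromopent-4-enal.
Enabling feature: C10 can be a one-carbon ketone bridge from C9 to C5, so a bicyclo[4.3.1]decan-10-one (six-membered ring C5–C6–C7–C8–C9–C10, seven-membered ring C1–C2–C3–C4–C5–C10–C9) hides the ring C1–C9, the C4=C5 alkene and the C9 ester.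
Forward: the carvone six-membered ring comes first, the aldol joins the C1–C4 chain at C5, palladium closes the seven-membered ring at C9–C1, methoxide opens the bicycle to the nine-membered ring, and the side chain is joined last.
Stereochemistry: C8 from (S)-carvone; C5 by axial aldol attack cis to the C8 substituent; C4 by an open-transition-state aldol; C9 fixed by the bridging ring closure; C4/C5 become the (E)-alkene by antiperiplanar fragmentation; (E)-C13=C14 by syn-hydrozirconation; C11=C12 geometry by thermodynamic transposition.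

Key step: step 11

Remark: the hinted tert-butyldimethylsilyl ether on the primary alcohol is replaced by tert-butyldiphenylsilyl so that it survives selective removal of a secondary triethylsilyl ether. A chelated lithium aldol is expected to give the wrong C4 epimer, so the aldol is run fluoride-initiated.

Step 1
Reactants: 1 tert-butyl acetate; 2 2,3-dibromopropene
Product: 4 tert-butyl 4-bromopent-4-enoate, via lithium ester enolate 3 (not isolated)
Conditions: LiN(i-Pr)2, THF, −78 °C; then 2, −78 → 0 °C
Reagents that add atoms: none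
Why: SN2 alkylation of a lithium ester enolate at the allylic bromide of 2 is standard enolate alkylation and leaves the vinylic bromide untouched.

Step 2
Reactants: 4 tert-butyl 4-bromopent-4-enoate
Product: 6 4-bromopent-4-enal, via aluminium hemiacetal 5 (not isolated)
Conditions: i-Bu2AlH, CH2Cl2, −78 °C; aq. potassium sodium tartrate
Reagents that add atoms: none
Why: Half-reduction of an ester with i-Bu2AlH stops at the tetrahedral aluminium hemiacetal at −78 °C, which releases the aldehyde on work-up, and the vinyl bromide is inert to the hydride.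

Step 3
Reactants: 7 (S)-carvone
Product: 8 (5S)-5-(3-hydroxyprop-1-en-2-yl)-2-methylcyclohex-2-en-1-one
Conditions: SeO2 (cat.), t-BuOOH, salicylic acid (cat.), CH2Cl2, rt
Reagents that add atoms: tert-butyl hydroperoxide CC(C)(C)OO
Why: Selenium dioxide allylic oxidation (ene reaction, then 2,3-sigmatropic shift) attacks the electron-rich 1,1-disubstituted alkene and not the enone, so the isopropenyl methyl is hydroxylated without touching the stereocentre.

Step 4
Reactants: 8 hydroxy enone
Product: 9 (5S)-5-[3-(tert-butyldiphenylsilyloxy)prop-1-en-2-yl]-2-methylcyclohex-2-en-1-one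
Conditions: t-BuPh2SiCl, imidazole, CH2Cl2, 0 °C → rt
Reagents that add atoms: tert-butyl(chloro)diphenylsilane CC(C)(C)[Si](Cl)(c1ccccc1)c1ccccc1
Why: Routine silylation of a primary allylic alcohol, giving an ether that tolerates hydride, fluoride catalysis at low temperature, phenoxide, buffered HF and methoxide.

Step 5
Reactants: 9 silyloxy enone
Product: 11 tert-butyl({2-[(1S)-4-methyl-3-(trimethylsilyloxy)cyclohex-3-en-1-yl]prop-2-en-1-yl}oxy)diphenylsilane, via lithium enolate 10 (not isolated)
Conditions: LiBH(s-Bu)3, THF, −78 °C; then Me3SiCl, Et3N, −78 → 0 °C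
Reagents that add atoms: chlorotrimethylsilane C[Si](C)(C)Cl
Why: Conjugate reduction of a β-unsubstituted cyclohexenone by the hindered borohydride gives the tetrasubstituted enolate regiospecifically, and O-silylation stores it as the enol silane (reductive enolate trapping).

Step 6
Reactants: 11 trimethylsilyl enol ether; 6 4-bromopent-4-enal
Product: 13 (2S,5S)-2-[(1R)-4-bromo-1-hydroxypent-4-en-1-yl]-5-[3-(tert-butyldiphenylsilyloxy)prop-1-en-2-yl]-2-methylcyclohexan-1-one, via O-trimethylsilyl aldol 12 (not isolated)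
Conditions: 6, (Me2N)3S+ Me3SiF2− (10 mol%), THF, −78 °C; then 1 M HCl, THF, 0 °C
Reagents that add atoms: none
Why: In this fluoride-initiated aldol of an enol silane the cation-free enolate should react through an open antiperiplanar transition state on the axial face cis to the C8 substituent (the usual face for dihydrocarvone-type enolates, setting quaternary C5 as S), with the aldehyde hydrogen over the ring and the chain beside the methyl group, which puts the C4 hydroxyl syn to C6 and anti to the methyl group (4R).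

Step 7
Reactants: 13 aldol
Product: 14 (2S,5S)-2-[(1R)-4-bromo-1-(triethylsilyloxy)pent-4-en-1-yl]-5-[3-(tert-butyldiphenylsilyloxy)prop-1-en-2-yl]-2-methylcyclohexan-1-one
Conditions: Et3SiOTf, 2,6-lutidine, CH2Cl2, −78 → 0 °C
Reagents that add atoms: triethylsilyl trifluoromethanesulfonate CC[Si](CC)(CC)OS(=O)(=O)C(F)(F)F
Why: Silyl triflate silylation works on hindered secondary alcohols, and masking the aldol hydroxyl prevents retro-aldol cleavage under the basic conditions of step 8 while staying removable beside the primary silyl ether.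

Step 8
Reactants: 14 bromoalkenyl ketone
Product: 15 (1S,2R,6R,7S)-7-[3-(tert-butyldiphenylsilyloxy)prop-1-en-2-yl]-1-methyl-5-methylidene-2-(triethylsilyloxy)bicyclo[4.3.1]decan-10-one
Conditions: Pd(PPh3)4 (10 mol%), KOPh, THF, 65 °C
Reagents that add atoms: none
Why: Palladium-catalysed intramolecular α-alkenylation of a ketone (oxidative addition of the vinyl bromide to zerovalent palladium, enolate capture, reductive elimination) can only use the C9 enolate because C5 is quaternary, and the axial C4 arm reaches C9 only on its own face, so C9–C1 forms cis to C5–C4 and fixes C9 (R) with the exocyclic methylene in place.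

Step 9
Reactants: 15 bicyclic silyl ether
Product: 16 (1S,2R,6R,7S)-7-[3-(tert-butyldiphenylsilyloxy)prop-1-en-2-yl]-2-hydroxy-1-methyl-5-methylidenebicyclo[4.3.1]decan-10-one
Conditions: HF·pyridine, pyridine, THF, 0 °C → rt
Reagents that add atoms: none
Why: Selective silyl ether cleavage: buffered HF removes the secondary triethylsilyl group much faster than the primary tert-butyldiphenylsilyl group, and the β-hydroxy ketone is stable in the weakly acidic medium.

Step 10
Reactants: 16 bicyclic hydroxy ketone
Product: 17 (1S,2R,6R,7S)-7-[3-(tert-butyldiphenylsilyloxy)prop-1-en-2-yl]-1-methyl-5-methylidene-10-oxobicyclo[4.3.1]decan-2-yl methanesulfonate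
Conditions: MeSO2Cl, Et3N, CH2Cl2, 0 °C
Reagents that add atoms: methanesulfonyl chloride CS(=O)(=O)Cl
Why: Mesylation through sulfene works on hindered secondary alcohols with retention at C4, and the β-keto mesylate cannot eliminate towards the ketone because C5 is quaternary.

Step 11
Reactants: 17 bicyclic keto mesylate
Product: 19 methyl (1R,2S,5E)-2-[3-(tert-butyldiphenylsilyloxy)prop-1-en-2-yl]-5-methyl-9-methylidenecyclonon-5-ene-1-carboxylate, via hemiketal alkoxide 18 (not isolated)
Conditions: NaOMe, MeOH–THF, 0 °C → rt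
Reagents that add atoms: sodium methoxide C[O-].[Na+]
Why: Methoxide adds to the strained C10 bridging ketone from the face of the three-carbon bridge, and in the hemiketal alkoxide 18 an oxygen lone pair, the C10–C5 bond and the C4–OMs bond are antiperiplanar, so C10–C5 cleavage, C4=C5 π-bond formation and mesylate loss occur together as a Grob fragmentation. The closest known reaction type is the alkoxide-induced, retro-Claisen-mode fragmentation of cyclic 1,3-keto sulfonates such as bicyclo[3.3.1]nonan-9-one 2-sulfonates to cyclooctenecarboxylates. No ring is closed: the nine-membered ring appears by cutting the bond shared by the six- and seven-membered rings, and C10 becomes the C9 methyl ester. No stereocentre is created and C8 and C9 are untouched; the C4 configuration is transferred stereospecifically into the alkene geometry. The (E) alkene needs C3 antiperiplanar to C6 about C4–C5, which holds in the conformer where the four-carbon bridge is turned away from the three-carbon bridge and the (4R) mesylate sits equatorial on the seven-membered ring, the only conformer in which this epimer has the leaving group anti to C5–C10. Elimination towards C5 is impossible, bridgehead C9 cannot enolise before ring opening, and low temperature with a short reaction time should keep the freed β,γ-unsaturated ester from epimerising or conjugating.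

Step 12
Reactants: 19 cyclononadiene ester
Product: 20 methyl (1R,2S,5E)-2-(3-hydroxyprop-1-en-2-yl)-5-methyl-9-methylidenecyclonon-5-ene-1-carboxylate
Conditions: Bu4NF, AcOH, THF, 0 °C → rt
Reagents that add atoms: none
Why: Fluoride cleavage of the silyl ether, buffered with acetic acid so that the ester α-centre C9 does not epimerise and the freed δ-hydroxy ester does not lactonise; 20 is used at once.

Step 13
Reactants: 20 allylic alcohol
Product: 21 methyl (1R,2S,5E)-5-methyl-9-methylidene-2-(3-oxoprop-1-en-2-yl)cyclonon-5-ene-1-carboxylate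
Conditions: MnO2, CH2Cl2, rt
Reagents that add atoms: none
Why: MnO2 oxidises allylic alcohols selectively under neutral conditions, giving the 2-substituted acrolein without touching the ester, the strained (E)-alkene or C8 and C9.

Step 14
Reactants: 22 2-methylbut-3-yn-2-ol
Product: 23 triethyl[(2-methylbut-3-yn-2-yl)oxy]silane
Conditions: Et3SiCl, imidazole, DMAP (cat.), DMF, rt
Reagents that add atoms: chlorotriethylsilane CC[Si](Cl)(CC)CC
Why: Standard silylation of an unhindered tertiary propargylic alcohol, giving an ether that tolerates hydrozirconation, organozinc addition and acylation.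

Step 15
Reactants: 23 silylated alkyne; 21 enal
Product: 26 methyl (1R,2S,5E)-2-[(4E)-3-hydroxy-6-methyl-6-(triethylsilyloxy)hepta-1,4-dien-2-yl]-5-methyl-9-methylidenecyclonon-5-ene-1-carboxylate (both C12 epimers), via alkenylzirconocene chloride 24 (not isolated), via alkenyl(methyl)zinc 25 (not isolated)
Conditions: 23, Cp2Zr(H)Cl, CH2Cl2, rt; Me2Zn, toluene, −65 °C; then 21, 0 °C
Reagents that add atoms: none
Why: Syn-hydrozirconation of the terminal alkyne gives the (E)-alkenyl metal, transmetalation to zinc gives a reagent that adds 1,2 to the enal and ignores the ester, and the uncontrolled C12 carbinol centre is erased in step 16.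

Step 16
Reactants: 26 bis-allylic alcohol
Product: 27 methyl (1R,2S,5E)-2-[(2Z,4E)-1-hydroxy-6-methyl-6-(triethylsilyloxy)hepta-2,4-dien-2-yl]-5-methyl-9-methylidenecyclonon-5-ene-1-carboxylate
Conditions: Ph3SiOReO3 (5 mol%), Et2O, 0 °C
Reagents that add atoms: none
Why: Rhenium-oxo-catalysed 1,3-transposition of an allylic alcohol is a reversible 3,3-shift through the perrhenate ester, so under thermodynamic control the hydroxyl should move to the primary carbon to give the conjugated, more substituted diene with the dienyl chain trans to ring carbon C8 (least allylic strain), as in the target.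

Step 17
Reactants: 27 dienyl alcohol
Product: 28 methyl (1R,2S,5E)-2-[(2Z,4E)-1-acetoxy-6-methyl-6-(triethylsilyloxy)hepta-2,4-dien-2-yl]-5-methyl-9-methylidenecyclonon-5-ene-1-carboxylate
Conditions: Ac2O, pyridine, DMAP (cat.), CH2Cl2, 0 °C
Reagents that add atoms: acetic anhydride CC(=O)OC(C)=O
Why: DMAP-catalysed acylation of the primary allylic alcohol is fast and, done straight after step 16, prevents lactonisation onto the C9 ester.

Step 18
Reactants: 28 silylated acetate
Product: 29 methyl (1R,2S,5E)-2-[(2Z,4E)-1-acetoxy-6-hydroxy-6-methylhepta-2,4-dien-2-yl]-5-methyl-9-methylidenecyclonon-5-ene-1-carboxylate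
Conditions: Bu4NF, AcOH, THF, 0 °C
Reagents that add atoms: none
Why: Acetic-acid-buffered fluoride removes the tertiary triethylsilyl ether without cleaving or shifting the allylic acetate and without ionising the tertiary dienylic alcohol.

**Compound list**
1 | tert-butyl acetate | CC(=O)OC(C)(C)C | starting material
2 | 2,3-dibromopropene | C=C(Br)CBr | starting material
3 | lithium 1-tert-butoxyethenolate | C=C(O[Li])OC(C)(C)C | intermediate
4 | tert-butyl 4-bromopent-4-enoate | C=C(Br)CCC(=O)OC(C)(C)C | intermediate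
5 | diisobutylaluminium 4-bromo-1-tert-butoxypent-4-en-1-olate (racemic) | C=C(Br)CCC(OC(C)(C)C)O[Al](CC(C)C)CC(C)C | intermediate
6 | 4-bromopent-4-enal | C=C(Br)CCC=O | intermediate
7 | (S)-carvone, (5S)-2-methyl-5-(prop-1-en-2-yl)cyclohex-2-en-1-one | CC1=CC[C@@H](CC1=O)C(C)=C | starting material
8 | (5S)-5-(3-hydroxyprop-1-en-2-yl)-2-methylcyclohex-2-en-1-one | CC1=CC[C@@H](CC1=O)C(=C)CO | intermediate
9 | (5S)-5-[3-(tert-butyldiphenylsilyloxy)prop-1-en-2-yl]-2-methylcyclohex-2-en-1-one | CC1=CC[C@@H](CC1=O)C(=C)CO[Si](c2ccccc2)(c2ccccc2)C(C)(C)C | intermediate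
10 | lithium (5S)-5-[3-(tert-butyldiphenylsilyloxy)prop-1-en-2-yl]-2-methylcyclohex-1-en-1-olate | CC1=C(O[Li])C[C@H](CC1)C(=C)CO[Si](c2ccccc2)(c2ccccc2)C(C)(C)C | intermediate
11 | tert-butyl({2-[(1S)-4-methyl-3-(trimethylsilyloxy)cyclohex-3-en-1-yl]prop-2-en-1-yl}oxy)diphenylsilane | CC1=C(O[Si](C)(C)C)C[C@H](CC1)C(=C)CO[Si](c2ccccc2)(c2ccccc2)C(C)(C)C | intermediate
12 | (2S,5S)-2-[(1R)-4-bromo-1-(trimethylsilyloxy)pent-4-en-1-yl]-5-[3-(tert-butyldiphenylsilyloxy)prop-1-en-2-yl]-2-methylcyclohexan-1-one | C=C(Br)CC[C@@H](O[Si](C)(C)C)[C@]1(C)CC[C@H](C(=C)CO[Si](c2ccccc2)(c2ccccc2)C(C)(C)C)CC1=O | intermediate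
13 | (2S,5S)-2-[(1R)-4-bromo-1-hydroxypent-4-en-1-yl]-5-[3-(tert-butyldiphenylsilyloxy)prop-1-en-2-yl]-2-methylcyclohexan-1-one | C=C(Br)CC[C@@H](O)[C@]1(C)CC[C@H](C(=C)CO[Si](c2ccccc2)(c2ccccc2)C(C)(C)C)CC1=O | intermediate
14 | (2S,5S)-2-[(1R)-4-bromo-1-(triethylsilyloxy)pent-4-en-1-yl]-5-[3-(tert-butyldiphenylsilyloxy)prop-1-en-2-yl]-2-methylcyclohexan-1-one | C=C(Br)CC[C@@H](O[Si](CC)(CC)CC)[C@]1(C)CC[C@H](C(=C)CO[Si](c2ccccc2)(c2ccccc2)C(C)(C)C)CC1=O | intermediate
15 | (1S,2R,6R,7S)-7-[3-(tert-butyldiphenylsilyloxy)prop-1-en-2-yl]-1-methyl-5-methylidene-2-(triethylsilyloxy)bicyclo[4.3.1]decan-10-one | C=C1CC[C@@H](O[Si](CC)(CC)CC)[C@]2(C)CC[C@H](C(=C)CO[Si](c3ccccc3)(c3ccccc3)C(C)(C)C)[C@H]1C2=O | intermediate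
16 | (1S,2R,6R,7S)-7-[3-(tert-butyldiphenylsilyloxy)prop-1-en-2-yl]-2-hydroxy-1-methyl-5-methylidenebicyclo[4.3.1]decan-10-one | C=C1CC[C@@H](O)[C@]2(C)CC[C@H](C(=C)CO[Si](c3ccccc3)(c3ccccc3)C(C)(C)C)[C@H]1C2=O | intermediate
17 | (1S,2R,6R,7S)-7-[3-(tert-butyldiphenylsilyloxy)prop-1-en-2-yl]-1-methyl-5-methylidene-10-oxobicyclo[4.3.1]decan-2-yl methanesulfonate | C=C1CC[C@@H](OS(C)(=O)=O)[C@]2(C)CC[C@H](C(=C)CO[Si](c3ccccc3)(c3ccccc3)C(C)(C)C)[C@H]1C2=O | intermediate
18 | sodium salt of the C10 methoxide adduct of 17 (methoxy group anti to the four-carbon bridge) | C=C1CC[C@@H](OS(C)(=O)=O)[C@]2(C)CC[C@H](C(=C)CO[Si](c3ccccc3)(c3ccccc3)C(C)(C)C)[C@H]1[C@@]2([O-])OC.[Na+] | intermediate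
19 | methyl (1R,2S,5E)-2-[3-(tert-butyldiphenylsilyloxy)prop-1-en-2-yl]-5-methyl-9-methylidenecyclonon-5-ene-1-carboxylate | C=C1CC/C=C(\C)CC[C@H](C(=C)CO[Si](c2ccccc2)(c2ccccc2)C(C)(C)C)[C@H]1C(=O)OC | intermediate
20 | methyl (1R,2S,5E)-2-(3-hydroxyprop-1-en-2-yl)-5-methyl-9-methylidenecyclonon-5-ene-1-carboxylate | C=C1CC/C=C(\C)CC[C@H](C(=C)CO)[C@H]1C(=O)OC | intermediate
21 | methyl (1R,2S,5E)-5-methyl-9-methylidene-2-(3-oxoprop-1-en-2-yl)cyclonon-5-ene-1-carboxylate | C=C1CC/C=C(\C)CC[C@H](C(=C)C=O)[C@H]1C(=O)OC | intermediate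
22 | 2-methylbut-3-yn-2-ol | CC(C)(O)C#C | starting material
23 | triethyl[(2-methylbut-3-yn-2-yl)oxy]silane | C#CC(C)(C)O[Si](CC)(CC)CC | intermediate
24 | chlorobis(cyclopentadienyl)[(1E)-3-methyl-3-(triethylsilyloxy)but-1-en-1-yl]zirconium (rings drawn σ-bound) | CC[Si](CC)(CC)OC(C)(C)/C=C/[Zr](Cl)(C1C=CC=C1)C1C=CC=C1 | intermediate
25 | methyl[(1E)-3-methyl-3-(triethylsilyloxy)but-1-en-1-yl]zinc | CC[Si](CC)(CC)OC(C)(C)/C=C/[Zn]C | intermediate
26 | methyl (1R,2S,5E)-2-[(4E)-3-hydroxy-6-methyl-6-(triethylsilyloxy)hepta-1,4-dien-2-yl]-5-methyl-9-methylidenecyclonon-5-ene-1-carboxylate (both C12 epimers) | C=C1CC/C=C(\C)CC[C@H](C(=C)C(O)/C=C/C(C)(C)O[Si](CC)(CC)CC)[C@H]1C(=O)OC | intermediate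
27 | methyl (1R,2S,5E)-2-[(2Z,4E)-1-hydroxy-6-methyl-6-(triethylsilyloxy)hepta-2,4-dien-2-yl]-5-methyl-9-methylidenecyclonon-5-ene-1-carboxylate | C=C1CC/C=C(\C)CC[C@H](/C(=C/C=C/C(C)(C)O[Si](CC)(CC)CC)CO)[C@H]1C(=O)OC | intermediate
28 | methyl (1R,2S,5E)-2-[(2Z,4E)-1-acetoxy-6-methyl-6-(triethylsilyloxy)hepta-2,4-dien-2-yl]-5-methyl-9-methylidenecyclonon-5-ene-1-carboxylate | C=C1CC/C=C(\C)CC[C@H](/C(=C/C=C/C(C)(C)O[Si](CC)(CC)CC)COC(C)=O)[C@H]1C(=O)OC | intermediate
29 | methyl (1R,2S,5E)-2-[(2Z,4E)-1-acetoxy-6-hydroxy-6-methylhepta-2,4-dien-2-yl]-5-methyl-9-methylidenecyclonon-5-ene-1-carboxylate | C=C1CC/C=C(\C)CC[C@H](/C(=C/C=C/C(C)(C)O)COC(C)=O)[C@H]1C(=O)OC | target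

**Step count**
Total: 18 steps. Longest linear sequence: 15 steps, from 7 to 29 (steps 3–13 and 15–18); steps 1–2 (aldehyde 6) and step 14 (alkyne 23) are side branches.

**Steps most likely to fail**

Step 6. The aldol may pass through a closed, cation- or silicon-bridged chair, or equilibrate by retro-aldol, instead of the open transition state. That would give poor or reversed face selectivity at the aldehyde carbon, and the C4 epimer leads to the (Z)-cyclononene. The fallback sets out from 9 and returns at 13. Compound 9 is reduced with LiBH(s-Bu)3 as in step 5 and the lithium enolate 10 is treated directly with 6 (THF, −78 °C, AcOH quench). The closed chair transition state should then give the C4-epimeric aldol F1 on purpose. A Mitsunobu reaction (4-nitrobenzoic acid, PPh3, i-PrO2CN=NCO2i-Pr, toluene, 0 °C → rt) inverts C4 to the 4-nitrobenzoate F2, and methanolysis (K2CO3, MeOH, 0 °C) gives 13.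

Step 8. Closure of the seven-membered ring at palladium may be slow, so that protodebromination, alkene migration or base-induced silyl loss followed by retro-aldol cleavage take over. The fallback sets out from 11 and returns at 15. The aldol of step 6 is run with pent-4-ynal in place of 6 and gives, through the O-trimethylsilyl alkynyl aldol F3, the alkynyl aldol F4. Et3SiOTf and 2,6-lutidine give the triethylsilyl ether F5, and t-BuMe2SiOTf with Et3N gives the silyl enol ether F6 (only C9 can enolise). A Ph3PAuCl/AgBF4-catalysed Conia-ene-type 7-exo-dig addition of the enol ether to the gold-activated alkyne (CH2Cl2–MeOH) then forms C9–C1 and the exocyclic methylene together and gives 15.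

Step 16. The transposition may stop short or lose regiocontrol, the Lewis-acidic rhenium oxo species may ionise the tertiary allylic silyl ether, or the freed primary alcohol may lactonise onto the C9 ester. The fallback sets out from 26 and returns at 28. Acetylation (Ac2O, pyridine, DMAP) gives the bis-allylic acetate F7. A Pd(PPh3)4-catalysed allylic transposition in THF (Tsuji–Trost-type ionisation to the pentadienyl palladium complex, return of acetate at the primary terminus under thermodynamic control) gives 28 directly, without passing through 27.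

Further compounds
F1 | step 6 | (2S,5S)-2-[(1S)-4-bromo-1-hydroxypent-4-en-1-yl]-5-[3-(tert-butyldiphenylsilyloxy)prop-1-en-2-yl]-2-methylcyclohexan-1-one | C=C(Br)CC[C@H](O)[C@]1(C)CC[C@H](C(=C)CO[Si](c2ccccc2)(c2ccccc2)C(C)(C)C)CC1=O
F2 | step 6 | 4-nitrobenzoate of 13, (1R) at the ester-bearing carbon | C=C(Br)CC[C@@H](OC(=O)c2ccc(cc2)[N+](=O)[O-])[C@]1(C)CC[C@H](C(=C)CO[Si](c3ccccc3)(c3ccccc3)C(C)(C)C)CC1=O
F3 | step 8 | (2S,5S)-5-[3-(tert-butyldiphenylsilyloxy)prop-1-en-2-yl]-2-methyl-2-[(1R)-1-(trimethylsilyloxy)pent-4-yn-1-yl]cyclohexan-1-one | C#CCC[C@@H](O[Si](C)(C)C)[C@]1(C)CC[C@H](C(=C)CO[Si](c2ccccc2)(c2ccccc2)C(C)(C)C)CC1=O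
F4 | step 8 | (2S,5S)-5-[3-(tert-butyldiphenylsilyloxy)prop-1-en-2-yl]-2-[(1R)-1-hydroxypent-4-yn-1-yl]-2-methylcyclohexan-1-one | C#CCC[C@@H](O)[C@]1(C)CC[C@H](C(=C)CO[Si](c2ccccc2)(c2ccccc2)C(C)(C)C)CC1=O
F5 | step 8 | (2S,5S)-5-[3-(tert-butyldiphenylsilyloxy)prop-1-en-2-yl]-2-methyl-2-[(1R)-1-(triethylsilyloxy)pent-4-yn-1-yl]cyclohexan-1-one | C#CCC[C@@H](O[Si](CC)(CC)CC)[C@]1(C)CC[C@H](C(=C)CO[Si](c2ccccc2)(c2ccccc2)C(C)(C)C)CC1=O
F6 | step 8 | tert-butyldimethylsilyl enol ether of F5 (C9=C10 enol ether) | C#CCC[C@@H](O[Si](CC)(CC)CC)[C@]1(C)CC[C@H](C(=C)CO[Si](c2ccccc2)(c2ccccc2)C(C)(C)C)C=C1O[Si](C)(C)C(C)(C)C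
F7 | step 16 | C12 acetate of 26 (both C12 epimers) | C=C1CC/C=C(\C)CC[C@H](C(=C)C(OC(C)=O)/C=C/C(C)(C)O[Si](CC)(CC)CC)[C@H]1C(=O)OC
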